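**Strategy.** The target is cut at C1''–C2'', the bond between the C6 benzylic methylene of ring A and the (E)-trisubstituted C2''=C3''(CH3) alkene. Such a unit is the footprint of a carbometalated terminal alkyne. In one operation the key step adds CH3 and aluminium syn across the alkyne of a seven-carbon fragment that already carries the C6'' stereocentre, then joins the (E)-alkenylalane to a C6 chloromethyl group under zerovalent nickel catalysis. C3''–CH3, C1''–C2'' and the alkene geometry are thereby fixed together. The precursors are pentakis-O-silylated 6-(chloromethyl)taxifolin, whose C6 carbon is placed by a 5-O-allyl Claisen rearrangement, and a silylated (R)-enynol.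

Key step: step 13

Conventions: flavonoid numbering (rings A, B, C; side chain C1''–C8'' counted from ring A); TBS = tert-butyldimethylsilyl. Every flavonoid intermediate keeps the (2R,3R) configuration of taxifolin.

Assumption: TBSCl/imidazole silylates the four non-chelated hydroxyls of taxifolin and leaves the 5-OH, which is hydrogen-bonded to the C4 carbonyl, free.

Remark: the target, chloride 12 and alkyne 18 were rechecked (2R, 3R, 6''R, 2''E) and need no correction. A fully silylated taxifolin could not be allylated at O5, so only four silyl groups go on at the start and the fifth follows the Claisen step.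

**Step 1**
Reactants: 1 (2R,3R)-taxifolin
Product: 2 (2R,3R)-3,7,3',4'-tetra-O-TBS-taxifolin (5-OH free)
Conditions: TBSCl (5 equiv), imidazole (10 equiv), DMAP (cat.), DMF, 0 °C → rt
Reagents that add atoms: tert-butyldimethylsilyl chloride, CC(C)(C)[Si](C)(C)Cl
Why: Imidazole-mediated O-silylation: the three free phenols and the C3 alcohol react, whereas the chelated 5-OH is too poor a nucleophile under these mild conditions, which also leave C2 and C3 untouched.

**Step 2**
Reactants: 2 (2R,3R)-3,7,3',4'-tetra-O-TBS-taxifolin; 3 allyl alcohol (prop-2-en-1-ol)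
Product: 4 (2R,3R)-5-O-allyl-3,7,3',4'-tetra-O-TBS-taxifolin
Conditions: PPh3, DIAD, THF, 0 °C → rt
Reagents that add atoms: none
Why: Mitsunobu etherification: the chelated but still acidic 5-OH is alkylated by the allyloxyphosphonium ion under neutral conditions, so the aryl silyl ethers and the base-sensitive ring C are not exposed to carbonate or alkoxide.

**Step 3**
Reactants: 4 (2R,3R)-5-O-allyl-3,7,3',4'-tetra-O-TBS-taxifolin
Product: 5 (2R,3R)-6-allyl-3,7,3',4'-tetra-O-TBS-taxifolin (5-OH free)
Conditions: Eu(fod)3 [Eu(C10H10F7O2)3] (10 mol%), PhCl, 120 °C, sealed tube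
Reagents that add atoms: none
Why: Aromatic Claisen rearrangement accelerated by two-point binding of europium to O4 and O5: the concerted [3,3] shift can deliver the allyl terminus only to C6, the sole ortho carbon bearing hydrogen, and tautomerisation then restores the chelated 5-OH.

**Step 4**
Reactants: 5 (2R,3R)-6-allyl-3,7,3',4'-tetra-O-TBS-taxifolin
Product: 6 (2R,3R)-6-allyl-3,5,7,3',4'-penta-O-TBS-taxifolin
Conditions: TBSOTf (1.5 equiv), 2,6-lutidine (3 equiv), CH2Cl2, −20 → 0 °C
Reagents that add atoms: tert-butyldimethylsilyl trifluoromethanesulfonate, CC(C)(C)[Si](C)(C)OS(=O)(=O)C(F)(F)F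
Why: Silyl triflate silylation: TBSOTf is electrophilic enough for the hindered, hydrogen-bonded 5-OH, and the weak hindered base 2,6-lutidine at low temperature should not enolise the C4 ketone toward C3.

**Step 5**
Reactants: 6 (2R,3R)-6-allyl-3,5,7,3',4'-penta-O-TBS-taxifolin
Product: 7 (2R,3R)-6-[(E)-prop-1-enyl]-3,5,7,3',4'-penta-O-TBS-taxifolin
Conditions: RuHCl(CO)(PPh3)3 (5 mol%), PhMe, 80 °C
Reagents that add atoms: none
Why: Ruthenium hydride-catalysed alkene isomerisation (hydrometalation/β-hydride elimination) moves the double bond into the internal benzylic position; the E/Z composition is irrelevant because both isomers are cleaved to the same aldehyde.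

**Step 6**
Reactants: 7 (2R,3R)-6-[(E)-prop-1-enyl]-3,5,7,3',4'-penta-O-TBS-taxifolin
Product: 9 (2R,3R)-6-formyl-3,5,7,3',4'-penta-O-TBS-taxifolin, via vicinal diol 8 (not isolated)
Conditions: OsO4 (2 mol%), NaIO4 (4 equiv), 2,6-lutidine (2 equiv), 1,4-dioxane/H2O (3:1), rt
Reagents that add atoms: osmium tetroxide, O=[Os](=O)(=O)=O; sodium periodate, [Na+].[O-]I(=O)(=O)=O
Why: Lemieux–Johnson oxidation: catalytic syn-dihydroxylation of the propenyl alkene and periodate cleavage of the glycol leave the C6 aldehyde, 2,6-lutidine buffering the medium so that the silyl ethers survive.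

**Step 7**
Reactants: 9 (2R,3R)-6-formyl-3,5,7,3',4'-penta-O-TBS-taxifolin
Product: 10 (2R,3R)-6-(hydroxymethyl)-3,5,7,3',4'-penta-O-TBS-taxifolin
Conditions: NaBH4 (1 equiv), CH2Cl2/EtOH (7:3), −78 → −40 °C; acetone, then aq. NH4Cl
Reagents that add atoms: none
Why: Chemoselective borohydride reduction: at low temperature the aldehyde is reduced well before the C4 aryl ketone, which is shielded by the C3 and C5 silyloxy groups, and the protic co-solvent protonates the benzylic alkoxide before a silyl group can migrate to it from O5 or O7.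

**Step 8**
Reactants: 10 (2R,3R)-6-(hydroxymethyl)-3,5,7,3',4'-penta-O-TBS-taxifolin
Product: 12 (2R,3R)-6-(chloromethyl)-3,5,7,3',4'-penta-O-TBS-taxifolin, via benzylic mesylate 11 (not isolated)
Conditions: MsCl (1.3 equiv), Et3N (2 equiv), LiCl (5 equiv), THF, 0 °C → rt; used at once
Reagents that add atoms: methanesulfonyl chloride, CS(=O)(=O)Cl; lithium chloride, [Li+].[Cl-]
Why: Mesylation followed by chloride displacement in the same flask: the electron-rich benzylic mesylate exchanges readily with chloride under buffered, non-acidic conditions that leave the silyl ethers in place.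

**Step 9**
Reactants: 13 pent-4-ynoic acid
Product: 15 N-methoxy-N-methylpent-4-ynamide, via acylimidazole 14 (not isolated)
Conditions: CDI, CH2Cl2, rt; then MeNH(OMe)·HCl, rt
Reagents that add atoms: 1,1'-carbonyldiimidazole, O=C(n1ccnc1)n1ccnc1; N,O-dimethylhydroxylamine hydrochloride, CNOC.Cl
Why: Amide formation through the acylimidazole: carbonyldiimidazole activates the acid and N,O-dimethylhydroxylamine opens 14 to the Weinreb amide without affecting the alkyne.

**Step 10**
Reactants: 15 N-methoxy-N-methylpent-4-ynamide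
Product: 16 2-methylhept-1-en-6-yn-3-one
Conditions: CH2=C(CH3)MgBr (2.3 equiv), THF, −20 → 0 °C; inverse quench into cold 1 M HCl
Reagents that add atoms: isopropenylmagnesium bromide, C=C(C)[Mg]Br
Why: Weinreb ketone synthesis: the chelated tetrahedral magnesium adduct prevents a second addition, the extra Grignard reagent covers deprotonation of the alkyne C–H, and the cold acidic inverse quench prevents conjugate addition of the released amine to the enone.

**Step 11**
Reactants: 16 2-methylhept-1-en-6-yn-3-one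
Product: 17 (3R)-2-methylhept-1-en-6-yn-3-ol
Conditions: (S)-Me-CBS oxazaborolidine (15 mol%), catecholborane (1.6 equiv), PhMe, −78 °C
Reagents that add atoms: none
Why: Corey–Bakshi–Shibata reduction: with the isopropenyl group as the larger substituent the (S)-oxazaborolidine directs hydride to the face that gives the (3R)-carbinol, and catecholborane at −78 °C does not hydroborate the alkyne or the alkene.

**Step 12**
Reactants: 17 (3R)-2-methylhept-1-en-6-yn-3-ol
Product: 18 (3R)-3-(tert-butyldimethylsilyloxy)-2-methylhept-1-en-6-yne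
Conditions: TBSCl, imidazole, DMF, rt
Reagents that add atoms: tert-butyldimethylsilyl chloride, CC(C)(C)[Si](C)(C)Cl
Why: Imidazole-mediated O-silylation of the secondary allylic alcohol; the stereocentre is not involved.

**Step 13**
Reactants: 18 (3R)-3-(tert-butyldimethylsilyloxy)-2-methylhept-1-en-6-yne; 12 (2R,3R)-6-(chloromethyl)-3,5,7,3',4'-penta-O-TBS-taxifolin
Product: 20 (2R,3R)-6-[(2E,6R)-6-(tert-butyldimethylsilyloxy)-3,7-dimethylocta-2,7-dien-1-yl]-3,5,7,3',4'-penta-O-TBS-taxifolin, via (E)-alkenyldimethylalane 19 (not isolated)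
Conditions: 18 (1.5 equiv), AlMe3 (3 equiv), Cp2ZrCl2 (0.4 equiv), CH2Cl2, 0 °C → rt; volatiles removed in vacuo, THF; then 12 (1 equiv), NiCl2(PPh3)2 (5 mol%)/n-BuLi (10 mol%) to give zerovalent nickel, THF, −20 → 0 °C
Reagents that add atoms: trimethylaluminium, C[Al](C)C
Why: Zirconium-catalysed methylalumination of the terminal alkyne followed by nickel-catalysed alkenyl–benzyl cross-coupling (carboalumination/Negishi-type coupling), the closest precedent being the union of (E)-2-methylalk-1-enylalanes with doubly ortho-substituted, polyoxygenated benzylic chlorides. A Zr–CH3 species activated by aluminium delivers carbon and metal to the same face of C6≡C7 of 18, the metal going to the unsubstituted terminus, so that in 19 the chain that becomes C4'' lies trans to aluminium. Zerovalent nickel inserts into the C–Cl bond of 12, the sp2 group passes from aluminium to nickel in preference to methyl, and reductive elimination forms C1''–C2'' with retention, which is why the C2''=C3'' alkene is (E). No ring is closed and no stereocentre is created; C2, C3 and C6'' pass through untouched. Chemoselectivity for the alkyne over the 1,1-disubstituted C7''=C8'' alkene follows from the far higher rate of alkyne carbometalation with Cp2ZrCl2. The C4 ketone and the silyl ethers are spared because excess AlMe3 is stripped before the coupling, the alane is tamed as its THF adduct, the carbonyl is flanked by the C3 and C5 silyloxy groups, and the temperature is low.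

**Step 14**
Reactants: 20 (2R,3R)-6-[(2E,6R)-6-(tert-butyldimethylsilyloxy)-3,7-dimethylocta-2,7-dien-1-yl]-3,5,7,3',4'-penta-O-TBS-taxifolin
Product: 21 (2R,3R)-6-[(2E,6R)-6-hydroxy-3,7-dimethylocta-2,7-dien-1-yl]taxifolin (CNP0280079.1)
Conditions: HF·pyridine (excess), pyridine, THF, 0 °C → rt (polypropylene vessel); Me3SiOMe quench
Reagents that add atoms: none
Why: Fluoride-mediated global desilylation: buffered HF·pyridine cleaves the four aryl and two secondary alkyl Si–O bonds without base (no C2 epimerisation or aerial oxidation of the flavanonol) and without enough acidity to add a phenol across the C2''=C3'' alkene; no stereocentre is touched.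

**Compound list**

1 | (2R,3R)-taxifolin | Oc1cc(O)c2c(c1)O[C@H](c1ccc(O)c(O)c1)[C@@H](O)C2=O | starting material
2 | (2R,3R)-3,7,3',4'-tetra-O-TBS-taxifolin (5-OH free) | c1c(O[Si](C)(C)C(C)(C)C)cc2c(c1O)C(=O)[C@H](O[Si](C)(C)C(C)(C)C)[C@@H](c1ccc(O[Si](C)(C)C(C)(C)C)c(O[Si](C)(C)C(C)(C)C)c1)O2 | intermediate
3 | allyl alcohol (prop-2-en-1-ol) | C=CCO | starting material
4 | (2R,3R)-5-O-allyl-3,7,3',4'-tetra-O-TBS-taxifolin | c1c(O[Si](C)(C)C(C)(C)C)cc2c(c1OCC=C)C(=O)[C@H](O[Si](C)(C)C(C)(C)C)[C@@H](c1ccc(O[Si](C)(C)C(C)(C)C)c(O[Si](C)(C)C(C)(C)C)c1)O2 | intermediate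
5 | (2R,3R)-6-allyl-3,7,3',4'-tetra-O-TBS-taxifolin (5-OH free) | C=CCc1c(O[Si](C)(C)C(C)(C)C)cc2c(c1O)C(=O)[C@H](O[Si](C)(C)C(C)(C)C)[C@@H](c1ccc(O[Si](C)(C)C(C)(C)C)c(O[Si](C)(C)C(C)(C)C)c1)O2 | intermediate
6 | (2R,3R)-6-allyl-3,5,7,3',4'-penta-O-TBS-taxifolin | C=CCc1c(O[Si](C)(C)C(C)(C)C)cc2c(c1O[Si](C)(C)C(C)(C)C)C(=O)[C@H](O[Si](C)(C)C(C)(C)C)[C@@H](c1ccc(O[Si](C)(C)C(C)(C)C)c(O[Si](C)(C)C(C)(C)C)c1)O2 | intermediate
7 | (2R,3R)-6-[(E)-prop-1-enyl]-3,5,7,3',4'-penta-O-TBS-taxifolin | C/C=C/c1c(O[Si](C)(C)C(C)(C)C)cc2c(c1O[Si](C)(C)C(C)(C)C)C(=O)[C@H](O[Si](C)(C)C(C)(C)C)[C@@H](c1ccc(O[Si](C)(C)C(C)(C)C)c(O[Si](C)(C)C(C)(C)C)c1)O2 | intermediate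
8 | (2R,3R)-6-(1,2-dihydroxypropyl)-3,5,7,3',4'-penta-O-TBS-taxifolin (mixture at the two new carbinol carbons) | CC(O)C(O)c1c(O[Si](C)(C)C(C)(C)C)cc2c(c1O[Si](C)(C)C(C)(C)C)C(=O)[C@H](O[Si](C)(C)C(C)(C)C)[C@@H](c1ccc(O[Si](C)(C)C(C)(C)C)c(O[Si](C)(C)C(C)(C)C)c1)O2 | intermediate (not isolated)
9 | (2R,3R)-6-formyl-3,5,7,3',4'-penta-O-TBS-taxifolin | O=Cc1c(O[Si](C)(C)C(C)(C)C)cc2c(c1O[Si](C)(C)C(C)(C)C)C(=O)[C@H](O[Si](C)(C)C(C)(C)C)[C@@H](c1ccc(O[Si](C)(C)C(C)(C)C)c(O[Si](C)(C)C(C)(C)C)c1)O2 | intermediate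
10 | (2R,3R)-6-(hydroxymethyl)-3,5,7,3',4'-penta-O-TBS-taxifolin | OCc1c(O[Si](C)(C)C(C)(C)C)cc2c(c1O[Si](C)(C)C(C)(C)C)C(=O)[C@H](O[Si](C)(C)C(C)(C)C)[C@@H](c1ccc(O[Si](C)(C)C(C)(C)C)c(O[Si](C)(C)C(C)(C)C)c1)O2 | intermediate
11 | (2R,3R)-6-[(methanesulfonyloxy)methyl]-3,5,7,3',4'-penta-O-TBS-taxifolin | CS(=O)(=O)OCc1c(O[Si](C)(C)C(C)(C)C)cc2c(c1O[Si](C)(C)C(C)(C)C)C(=O)[C@H](O[Si](C)(C)C(C)(C)C)[C@@H](c1ccc(O[Si](C)(C)C(C)(C)C)c(O[Si](C)(C)C(C)(C)C)c1)O2 | intermediate (not isolated)
12 | (2R,3R)-6-(chloromethyl)-3,5,7,3',4'-penta-O-TBS-taxifolin | ClCc1c(O[Si](C)(C)C(C)(C)C)cc2c(c1O[Si](C)(C)C(C)(C)C)C(=O)[C@H](O[Si](C)(C)C(C)(C)C)[C@@H](c1ccc(O[Si](C)(C)C(C)(C)C)c(O[Si](C)(C)C(C)(C)C)c1)O2 | intermediate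
13 | pent-4-ynoic acid | C#CCCC(=O)O | starting material
14 | 1-(1H-imidazol-1-yl)pent-4-yn-1-one | C#CCCC(=O)n1ccnc1 | intermediate (not isolated)
15 | N-methoxy-N-methylpent-4-ynamide | C#CCCC(=O)N(C)OC | intermediate
16 | 2-methylhept-1-en-6-yn-3-one | C=C(C)C(=O)CCC#C | intermediate
17 | (3R)-2-methylhept-1-en-6-yn-3-ol | C=C(C)[C@H](O)CCC#C | intermediate
18 | (3R)-3-(tert-butyldimethylsilyloxy)-2-methylhept-1-en-6-yne | C=C(C)[C@H](O[Si](C)(C)C(C)(C)C)CCC#C | intermediate
19 | [(1E,5R)-5-(tert-butyldimethylsilyloxy)-2,6-dimethylhepta-1,6-dien-1-yl]dimethylalane | C=C(C)[C@H](O[Si](C)(C)C(C)(C)C)CC/C(C)=C/[Al](C)C | intermediate (not isolated)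
20 | (2R,3R)-6-[(2E,6R)-6-(tert-butyldimethylsilyloxy)-3,7-dimethylocta-2,7-dien-1-yl]-3,5,7,3',4'-penta-O-TBS-taxifolin | C=C(C)[C@H](O[Si](C)(C)C(C)(C)C)CC/C(C)=C/Cc1c(O[Si](C)(C)C(C)(C)C)cc2c(c1O[Si](C)(C)C(C)(C)C)C(=O)[C@H](O[Si](C)(C)C(C)(C)C)[C@@H](c1ccc(O[Si](C)(C)C(C)(C)C)c(O[Si](C)(C)C(C)(C)C)c1)O2 | intermediate
21 | (2R,3R)-6-[(2E,6R)-6-hydroxy-3,7-dimethylocta-2,7-dien-1-yl]taxifolin | C=C(C)[C@H](O)CC/C(C)=C/Cc1c(O)cc2c(c1O)C(=O)[C@H](O)[C@@H](c1ccc(O)c(O)c1)O2 | target

**Step count.** Total: 14 steps. Longest linear sequence: 10 steps (1 → 21 through steps 1–8, 13 and 14); the alkyne branch (steps 9–12) joins at step 13.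

**Steps most likely to fail**

Risk 1, step 13. Transfer of the alkenyl group to nickel may be outrun by Lewis-acid-driven ionisation of the electron-rich benzylic chloride, by methyl transfer, or by carbonyl addition at C4. Oxidative addition may also be slowed by the two flanking silyloxy groups. The fallback reverses the polarity of the same C1''–C2'' bond formation. Setting out from alane 19, iodinolysis (I2, THF, −30 °C) would give, with retention, (1E,5R)-5-(tert-butyldimethylsilyloxy)-1-iodo-2,6-dimethylhepta-1,6-diene F1. Setting out from chloride 12, LiCl-mediated zinc insertion (Zn dust, LiCl, THF, rt) would give the benzylic zinc chloride F2, a reagent class that tolerates hindered ketones. Negishi coupling of F2 with F1 under Pd(OAc)2 and SPhos (2-dicyclohexylphosphino-2',6'-dimethoxybiphenyl) in THF at rt comes back to the route at 20.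

Risk 2, step 3. The [3,3] shift of an unsubstituted allyl ether may need temperatures at which silyl groups migrate, ring C opens and recloses with loss of the C2 configuration, or the allyl group drifts on to C8 by a Cope shift. The fallback places the C6 carbon by hydroxyl-directed formylation instead of a sigmatropic shift. Setting out from 2, magnesium-mediated ortho-formylation (Casnati–Skattebøl; MgCl2, Et3N, paraformaldehyde, MeCN, reflux) can only functionalise the position ortho to the free 5-OH. It would give (2R,3R)-6-formyl-3,7,3',4'-tetra-O-TBS-taxifolin F3. Silylation of its 5-OH (TBSOTf, 2,6-lutidine, CH2Cl2, −20 → 0 °C) comes back to the route at aldehyde 9 and bypasses 4 to 8.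

Risk 3, step 11. Facial discrimination between the isopropenyl and 3-butynyl groups may be insufficient. The minor enantiomer would then be carried through to an inseparable C6'' epimer of 21. The fallback is a kinetic resolution instead of an asymmetric reduction. Setting out from 16, Luche reduction (NaBH4, CeCl3·7H2O, MeOH, 0 °C) would give racemic 2-methylhept-1-en-6-yn-3-ol F4. Sharpless kinetic resolution (Ti(OiPr)4, L-(+)-diisopropyl tartrate, t-BuOOH (0.6 equiv), 4 Å molecular sieves, CH2Cl2, −20 °C) should epoxidise the (S)-enantiomer to the erythro epoxy alcohol (1S)-1-[(2R)-2-methyloxiran-2-yl]pent-4-yn-1-ol F5. The unreacted (R)-alcohol is separated by chromatography and re-enters the route at 17.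

**Further compounds**

F1 | step 13 | (1E,5R)-5-(tert-butyldimethylsilyloxy)-1-iodo-2,6-dimethylhepta-1,6-diene | C=C(C)[C@H](O[Si](C)(C)C(C)(C)C)CC/C(C)=C/I
F2 | step 13 | {[(2R,3R)-3,5,7,3',4'-penta-O-TBS-taxifolin-6-yl]methyl}zinc chloride | Cl[Zn]Cc1c(O[Si](C)(C)C(C)(C)C)cc2c(c1O[Si](C)(C)C(C)(C)C)C(=O)[C@H](O[Si](C)(C)C(C)(C)C)[C@@H](c1ccc(O[Si](C)(C)C(C)(C)C)c(O[Si](C)(C)C(C)(C)C)c1)O2
F3 | step 3 | (2R,3R)-6-formyl-3,7,3',4'-tetra-O-TBS-taxifolin (5-OH free) | O=Cc1c(O[Si](C)(C)C(C)(C)C)cc2c(c1O)C(=O)[C@H](O[Si](C)(C)C(C)(C)C)[C@@H](c1ccc(O[Si](C)(C)C(C)(C)C)c(O[Si](C)(C)C(C)(C)C)c1)O2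
F4 | step 11 | racemic 2-methylhept-1-en-6-yn-3-ol | C=C(C)C(O)CCC#C
F5 | step 11 | (1S)-1-[(2R)-2-methyloxiran-2-yl]pent-4-yn-1-ol | C#CCC[C@H](O)[C@@]1(C)CO1
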